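What stops this flask before 2.5 d, and how much product stands by then?

substrate 23 mM; coupling partner 23.0 mM; protic impurity 6.90 mM; free catalyst 39 µM; time 2.5 d

    substrate + free catalyst → catalyst intermediate A (k1 = 31 M⁻¹ s⁻¹)
    coupling partner + catalyst intermediate A → catalyst intermediate B (k2 = 33 M⁻¹ s⁻¹)
    catalyst intermediate B → by-product + catalyst intermediate C (k3 = 0.76 s⁻¹)
    catalyst intermediate C → free catalyst + product (k4 = 0.79 s⁻¹)
    coupling partner + protic impurity → quenched reagent (k5 = 0.15 M⁻¹ s⁻¹)

- at 2.5 d, what has stopped the reaction, if anything has (no working catalyst is left / it is still moving / all of the substrate has reacted / forward and back rates have come level / the coupling partner has run out first)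
- how much of the substrate has reacted by 2.5 d
- how much product there is at 2.5 d, in percent of the substrate charged

- the reaction counts as stopped when no species that holds the substrate changes by six tenths of a point or more over the second half of the time
- run time (flask): 2.5 d

Who takes the coupling partner? Two takers compete for it: catalyst intermediate A, which makes one product for each partner it takes, and the protic impurity, which makes quenched reagent.

Who is faster at the start? The quench runs at 23.8 µM s⁻¹. One turn of the cycle, with its steps taken in series, gives 7.36 µM s⁻¹, so the quench leads.

What do you reckon with, then? I use the partner budget, the partner left for the cycle once the impurity has taken its whole charge, [partner] minus [impurity] at the start: 16.1 mM. That is less than the 23 mM of substrate, so in this flask the partner is the limiting reagent, and the product comes to 70.0% of the substrate.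

But does the impurity really lose its whole charge? Coupling runs at most at k[second step] times the catalyst charge times [partner], while quenching runs at k[quench] times [partner] times [impurity]. Dividing the two cancels [partner], and integrating gives a closed form: the impurity left is at most exp(−k[quench] × product ÷ (k[second step] × catalyst charge)). With the budget as the product, that is 15.3% of its charge. So my range for this flask runs from 70.0% up to 74.6%.

Is there time? With the catalyst sitting as intermediate A, the partner falls pseudo-first-order with a lifetime of 0.216 h, far shorter than the run. I commit to the partner stopping this flask.

The forecast says the coupling partner has run out first, with 70.5% conversion and 70.3% product, since “The cycle needs only a few hours at most to use that up”. Its single values lie inside my range.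

In the flask, the coupling partner has run out first, with 0% of the partner left, 70.5% conversion and 70.4% product. At 2.50 d the impurity in this flask stands at 1.2% of its charge, under my bound, and the budget with that remainder added back gives 70.4% of the substrate. A neighbour flask, the same but for its substrate, holds 5.8 mM of substrate, less than the budget, so the budget leaves 44.8% of the partner charge unused; that neighbour flask reached 100% product and kept 45% of its partner at 2.50 d.

The constants used here come from no measurement, and the outcome is calculated.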